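**Strategy.** The γ-lactone is traced back to a cyclobutanone. A [2+2] cycloaddition of a chiral keteniminium ion with a terminal alkene forms in one operation the bond from the later lactone carbonyl carbon to its α-carbon and the ring-fusion bond between the β- and O-bearing γ-carbons, which the five-membered and ten-membered rings share; Baeyer–Villiger oxidation then inserts the ring oxygen. The step exploits the C(=O)–CH(CH3)–CH–CH(O) chain of the lactone ring, a masked ketene–alkene adduct. Its precursors are the 3-(benzyloxy)propanamide of (2S,5S)-2,5-dimethylpyrrolidine and silylated but-3-en-1-ol. Side chains are then grown and the (Z,Z)-cyclodecadiene is closed last by metathesis.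

Key step: step 3

Assumption: the (2S,5S) auxiliary is taken to direct the alkene to the keteniminium face that leads to the (3S)-cyclobutanone; if the sense of induction were the opposite, the (2R,5R) amine would be used with no other change.

Step 1
Reactants: 1 3-(benzyloxy)propanoic acid; 2 (2S,5S)-2,5-dimethylpyrrolidine
Product: 4 3-(benzyloxy)-1-[(2S,5S)-2,5-dimethylpyrrolidin-1-yl]propan-1-one, via 3-(benzyloxy)propanoyl chloride 3 (not isolated)
Conditions: (COCl)2, DMF (cat.), CH2Cl2, 0 °C to rt; then 2, Et3N, CH2Cl2, 0 °C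
Reagents that add atoms: none
Why: Schotten–Baumann-type N-acylation through the acid chloride is reliable even with the hindered C2-symmetric secondary amine and installs the auxiliary that later controls the cycloaddition.

Step 2
Reactants: 5 but-3-en-1-ol
Product: 6 (but-3-en-1-yloxy)(tert-butyl)diphenylsilane
Conditions: TBDPSCl, imidazole, CH2Cl2, rt
Reagents that add atoms: tert-butyl(chloro)diphenylsilane, CC(C)(C)[Si](Cl)(c1ccccc1)c1ccccc1
Why: Imidazole-promoted silylation gives a robust primary silyl ether that should survive amide activation, enolate chemistry and hydrogenolysis.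

Step 3
Reactants: 4 3-(benzyloxy)-1-[(2S,5S)-2,5-dimethylpyrrolidin-1-yl]propan-1-one; 6 (but-3-en-1-yloxy)(tert-butyl)diphenylsilane
Product: 9 (2S,3S)-2-[(benzyloxy)methyl]-3-{2-[(tert-butyldiphenylsilyl)oxy]ethyl}cyclobutan-1-one, via keteniminium triflate 7 (not isolated), via cyclobutaniminium triflate 8 (not isolated)
Conditions: Tf2O, 2,4,6-collidine, 6 (3 equiv), ClCH2CH2Cl, 0 °C to 60 °C; then aq NaHCO3, CH2Cl2, rt
Reagents that add atoms: water, O
Why: O-Triflation of amide 4 and loss of triflic acid to collidine give keteniminium ion 7, whose electrophilic central carbon is attacked by the terminal CH2 of alkene 6 while the developing secondary cation at the internal alkene carbon collapses onto the α-carbon, an asynchronous [2+2] cycloaddition that gives cyclobutaniminium 8 and, after hydrolysis, ketone 9. The closest known reaction type is the keteniminium–olefin [2+2] cycloaddition of tertiary amides bearing C2-symmetric pyrrolidine auxiliaries. The four-membered ring is closed by the cycloaddition itself, both new C–C bonds (carbonyl carbon to CH2, and CH to CH) forming in one bimolecular event. C3 of the cyclobutanone (the later lactone β-carbon) is set by the facial bias that the two pyrrolidine methyl groups impose on the keteniminium ion, and C2 (the later O-bearing γ-carbon) is set thermodynamically, the 2,3-cis iminium ion equilibrating to trans through its enamine in the presence of collidine. The step needs Markovnikov regioselectivity, secured by the polarity of the partners (iminium carbon to the unsubstituted alkene terminus), and chemoselectivity, secured because 6 holds no other π-nucleophile and both ethers are inert to the triflate salts.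

Step 4
Reactants: 9 (2S,3S)-2-[(benzyloxy)methyl]-3-{2-[(tert-butyldiphenylsilyl)oxy]ethyl}cyclobutan-1-one
Product: 10 (4S,5S)-5-[(benzyloxy)methyl]-4-{2-[(tert-butyldiphenylsilyl)oxy]ethyl}oxolan-2-one
Conditions: mCPBA, NaHCO3, CH2Cl2, 0 °C
Reagents that add atoms: 3-chloroperbenzoic acid, OOC(=O)c1cccc(Cl)c1
Why: Baeyer–Villiger oxidation of the strained cyclobutanone is fast and regioselective, the secondary α-carbon migrating with retention in preference to the CH2 group, so the O-bearing stereocentre is delivered unchanged.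

Step 5
Reactants: 10 (4S,5S)-5-[(benzyloxy)methyl]-4-{2-[(tert-butyldiphenylsilyl)oxy]ethyl}oxolan-2-one
Product: 12 (3S,4S,5S)-5-[(benzyloxy)methyl]-4-{2-[(tert-butyldiphenylsilyl)oxy]ethyl}-3-methyloxolan-2-one (3,4-trans), via lithium enolate 11 (not isolated)
Conditions: LDA, THF, −78 °C; MeI, −78 to −40 °C
Reagents that add atoms: iodomethane, CI
Why: Lactone enolate alkylation introduces the α-methyl carbon anti to the β side chain (3,4-trans), an outcome that is inverted in the next step.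

Step 6
Reactants: 12 (3S,4S,5S)-5-[(benzyloxy)methyl]-4-{2-[(tert-butyldiphenylsilyl)oxy]ethyl}-3-methyloxolan-2-one
Product: 14 (3R,4S,5S)-5-[(benzyloxy)methyl]-4-{2-[(tert-butyldiphenylsilyl)oxy]ethyl}-3-methyloxolan-2-one (3,4-cis), via lithium enolate 13 (not isolated)
Conditions: LDA, THF, −78 °C; then 2,6-di-tert-butyl-4-methylphenol, THF, −78 °C
Reagents that add atoms: none
Why: Kinetic protonation of the planar enolate by the bulky phenol from the face opposite the β-substituent places the new hydrogen trans and the methyl group cis to the C4 side chain, giving the contra-thermodynamic 3R centre.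

Step 7
Reactants: 14 (3R,4S,5S)-5-[(benzyloxy)methyl]-4-{2-[(tert-butyldiphenylsilyl)oxy]ethyl}-3-methyloxolan-2-one
Product: 15 (3R,4S,5S)-4-{2-[(tert-butyldiphenylsilyl)oxy]ethyl}-5-(hydroxymethyl)-3-methyloxolan-2-one
Conditions: H2 (1 atm), Pd/C, EtOAc, rt
Reagents that add atoms: none
Why: Hydrogenolysis removes the benzyl ether while no alkene is yet present and leaves silyl ether, lactone and the α-stereocentre untouched.

Step 8
Reactants: 15 (3R,4S,5S)-4-{2-[(tert-butyldiphenylsilyl)oxy]ethyl}-5-(hydroxymethyl)-3-methyloxolan-2-one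
Product: 16 (2S,3S,4R)-3-{2-[(tert-butyldiphenylsilyl)oxy]ethyl}-4-methyl-5-oxooxolane-2-carbaldehyde
Conditions: Dess–Martin periodinane, NaHCO3, CH2Cl2, 0 °C to rt
Reagents that add atoms: none
Why: Dess–Martin oxidation under buffered conditions should give the α-oxygenated aldehyde without epimerisation of the adjacent centre.

Step 9
Reactants: 16 (2S,3S,4R)-3-{2-[(tert-butyldiphenylsilyl)oxy]ethyl}-4-methyl-5-oxooxolane-2-carbaldehyde
Product: 17 (3R,4S,5S)-4-{2-[(tert-butyldiphenylsilyl)oxy]ethyl}-5-[(Z)-2-iodoprop-1-en-1-yl]-3-methyloxolan-2-one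
Conditions: [Ph3PEt]I, n-BuLi, THF; I2, −78 °C; NaHMDS, −78 °C; then 16, −78 to −20 °C
Reagents that add atoms: ethyltriphenylphosphonium iodide, CC[P+](c1ccccc1)(c1ccccc1)c1ccccc1.[I-]; iodine, II
Why: The Stork–Zhao–Wittig olefination with the α-iodo ylide is Z-selective and fixes the cis relationship of the lactone carbon and the later C3 substituent across the trisubstituted alkene.

Step 10
Reactants: 17 (3R,4S,5S)-4-{2-[(tert-butyldiphenylsilyl)oxy]ethyl}-5-[(Z)-2-iodoprop-1-en-1-yl]-3-methyloxolan-2-one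
Product: 18 (Z)-3-[(2S,3S,4R)-3-{2-[(tert-butyldiphenylsilyl)oxy]ethyl}-4-methyl-5-oxooxolan-2-yl]-2-methylprop-2-enal
Conditions: CO (3 atm), Pd(PPh3)4 (5 mol%), Bu3SnH (slow addition), THF, 50 °C
Reagents that add atoms: carbon monoxide, [C-]#[O+]
Why: Palladium-catalysed formylation (oxidative addition to zerovalent palladium, CO insertion, hydride transfer from tin) proceeds with retention of alkene geometry and tolerates lactone and silyl ether.

Step 11
Reactants: 18 (Z)-3-[(2S,3S,4R)-3-{2-[(tert-butyldiphenylsilyl)oxy]ethyl}-4-methyl-5-oxooxolan-2-yl]-2-methylprop-2-enal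
Product: 19 (3R,4S,5S)-4-{2-[(tert-butyldiphenylsilyl)oxy]ethyl}-5-[(1Z,3S)-3-hydroxy-2-methylhexa-1,5-dien-1-yl]-3-methyloxolan-2-one
Conditions: (−)-Ipc2B(allyl) (1 M in pentane), Et2O, −78 °C; then NaBO3·4H2O, THF/H2O, rt
Reagents that add atoms: (−)-B-allyldiisopinocampheylborane, C=CCB([C@@H]1C[C@@H]2C[C@H]([C@H]1C)C2(C)C)[C@@H]1C[C@@H]2C[C@H]([C@H]1C)C2(C)C
Why: Brown allylboration through a chair-like Zimmerman–Traxler transition state is reagent-controlled, the (+)-α-pinene-derived borane giving the 3S carbinol, and the aldehyde reacts far faster than the lactone.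

Step 12
Reactants: 19 (3R,4S,5S)-4-{2-[(tert-butyldiphenylsilyl)oxy]ethyl}-5-[(1Z,3S)-3-hydroxy-2-methylhexa-1,5-dien-1-yl]-3-methyloxolan-2-one
Product: 20 (1Z,3S)-1-[(2S,3S,4R)-3-{2-[(tert-butyldiphenylsilyl)oxy]ethyl}-4-methyl-5-oxooxolan-2-yl]-2-methylhexa-1,5-dien-3-yl acetate
Conditions: Ac2O, pyridine, DMAP (cat.), CH2Cl2, rt
Reagents that add atoms: acetic anhydride, CC(=O)OC(C)=O
Why: DMAP-catalysed acylation of the secondary allylic alcohol installs the first acetate of the target.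

Step 13
Reactants: 20 (1Z,3S)-1-[(2S,3S,4R)-3-{2-[(tert-butyldiphenylsilyl)oxy]ethyl}-4-methyl-5-oxooxolan-2-yl]-2-methylhexa-1,5-dien-3-yl acetate
Product: 21 (1Z,3S)-1-[(2S,3S,4R)-3-(2-hydroxyethyl)-4-methyl-5-oxooxolan-2-yl]-2-methylhexa-1,5-dien-3-yl acetate
Conditions: TBAF, AcOH (1:1), THF, rt
Reagents that add atoms: none
Why: Fluoride cleaves the primary silyl ether, and the acetic acid buffer keeps the medium non-basic so that acetate, lactone and the epimerisable α-methyl centre survive.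

Step 14
Reactants: 21 (1Z,3S)-1-[(2S,3S,4R)-3-(2-hydroxyethyl)-4-methyl-5-oxooxolan-2-yl]-2-methylhexa-1,5-dien-3-yl acetate
Product: 22 (1Z,3S)-2-methyl-1-[(2S,3S,4R)-4-methyl-5-oxo-3-(2-oxoethyl)oxolan-2-yl]hexa-1,5-dien-3-yl acetate
Conditions: Dess–Martin periodinane, NaHCO3, CH2Cl2, 0 °C to rt
Reagents that add atoms: none
Why: Dess–Martin oxidation gives the aldehyde under neutral conditions compatible with the allylic acetate and both alkenes.

Step 15
Reactants: 22 (1Z,3S)-2-methyl-1-[(2S,3S,4R)-4-methyl-5-oxo-3-(2-oxoethyl)oxolan-2-yl]hexa-1,5-dien-3-yl acetate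
Product: 23 (1Z,3S)-1-[(2S,3S,4R)-3-(2-hydroxy-3-methylbut-3-en-1-yl)-4-methyl-5-oxooxolan-2-yl]-2-methylhexa-1,5-dien-3-yl acetate (both epimers at the new carbinol)
Conditions: 2-bromopropene, CrCl2 (4 equiv), NiCl2 (1 mol%), DMF, rt
Reagents that add atoms: 2-bromopropene, CC(Br)=C
Why: The Nozaki–Hiyama–Kishi reaction adds the isopropenyl group chemoselectively to the aldehyde in the presence of lactone and acetate, and the unselective new carbinol centre is corrected in the next two steps.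

Step 16
Reactants: 23 (1Z,3S)-1-[(2S,3S,4R)-3-(2-hydroxy-3-methylbut-3-en-1-yl)-4-methyl-5-oxooxolan-2-yl]-2-methylhexa-1,5-dien-3-yl acetate
Product: 24 (1Z,3S)-2-methyl-1-[(2S,3S,4R)-4-methyl-3-(3-methyl-2-oxobut-3-en-1-yl)-5-oxooxolan-2-yl]hexa-1,5-dien-3-yl acetate
Conditions: Dess–Martin periodinane, NaHCO3, CH2Cl2, 0 °C
Reagents that add atoms: none
Why: Dess–Martin oxidation of the allylic alcohol removes the unselective stereocentre and gives the isopropenyl ketone for asymmetric reduction.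

Step 17
Reactants: 24 (1Z,3S)-2-methyl-1-[(2S,3S,4R)-4-methyl-3-(3-methyl-2-oxobut-3-en-1-yl)-5-oxooxolan-2-yl]hexa-1,5-dien-3-yl acetate
Product: 25 (1Z,3S)-1-{(2S,3S,4R)-3-[(2R)-2-hydroxy-3-methylbut-3-en-1-yl]-4-methyl-5-oxooxolan-2-yl}-2-methylhexa-1,5-dien-3-yl acetate
Conditions: (S)-2-methyl-CBS-oxazaborolidine (20 mol%), catecholborane, toluene, −78 °C
Reagents that add atoms: none
Why: Corey–Bakshi–Shibata reduction treats the isopropenyl group as the large substituent and should give the 9R allylic alcohol under catalyst control, while catecholborane at low temperature spares lactone, acetate and alkenes.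

Step 18
Reactants: 25 (1Z,3S)-1-{(2S,3S,4R)-3-[(2R)-2-hydroxy-3-methylbut-3-en-1-yl]-4-methyl-5-oxooxolan-2-yl}-2-methylhexa-1,5-dien-3-yl acetate
Product: 26 (1Z,3S)-1-{(2S,3S,4R)-3-[(2R)-2-acetoxy-3-methylbut-3-en-1-yl]-4-methyl-5-oxooxolan-2-yl}-2-methylhexa-1,5-dien-3-yl acetate
Conditions: Ac2O, pyridine, DMAP (cat.), CH2Cl2, rt
Reagents that add atoms: acetic anhydride, CC(=O)OC(C)=O
Why: DMAP-catalysed acylation installs the second acetate without touching any stereocentre.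

Step 19
Reactants: 26 (1Z,3S)-1-{(2S,3S,4R)-3-[(2R)-2-acetoxy-3-methylbut-3-en-1-yl]-4-methyl-5-oxooxolan-2-yl}-2-methylhexa-1,5-dien-3-yl acetate
Product: 27 target CNP0226482.4, (3S,6S,7S,9R,11R)-3,9-diacetoxy-11,13-dihydrogermacra-1(10)Z,4Z-dien-12,6-olide (germacrane numbering)
Conditions: second-generation Grubbs catalyst (10 mol%), toluene (1 mM), 80 °C
Reagents that add atoms: none
Why: Ring-closing metathesis starts at the monosubstituted alkene and closes onto the 1,1-disubstituted alkene with loss of ethylene, and the new trisubstituted alkene is expected to be Z because an E alkene would be far more strained in a ten-membered ring that already holds a Z alkene and a trans-fused lactone.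

**Compound list**

1 | 3-(benzyloxy)propanoic acid | OC(=O)CCOCc1ccccc1 | starting material
2 | (2S,5S)-2,5-dimethylpyrrolidine | C[C@H]1CC[C@H](C)N1 | starting material
3 | 3-(benzyloxy)propanoyl chloride | ClC(=O)CCOCc1ccccc1 | intermediate
4 | 3-(benzyloxy)-1-[(2S,5S)-2,5-dimethylpyrrolidin-1-yl]propan-1-one | O=C(CCOCc1ccccc1)N1[C@@H](C)CC[C@@H]1C | intermediate
5 | but-3-en-1-ol | C=CCCO | starting material
6 | (but-3-en-1-yloxy)(tert-butyl)diphenylsilane | C=CCCO[Si](c1ccccc1)(c1ccccc1)C(C)(C)C | intermediate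
7 | (2S,5S)-1-[3-(benzyloxy)prop-1-en-1-ylidene]-2,5-dimethylpyrrolidinium triflate (keteniminium salt) | C(=C=[N+]1[C@@H](C)CC[C@@H]1C)COCc1ccccc1.[O-]S(=O)(=O)C(F)(F)F | intermediate
8 | (2S,5S)-1-{(2R,3R)-2-[(benzyloxy)methyl]-3-[2-(tert-butyldiphenylsilyloxy)ethyl]cyclobutylidene}-2,5-dimethylpyrrolidinium triflate | O(Cc1ccccc1)C[C@H]1C(=[N+]2[C@@H](C)CC[C@@H]2C)C[C@@H]1CCO[Si](c1ccccc1)(c1ccccc1)C(C)(C)C.[O-]S(=O)(=O)C(F)(F)F | intermediate
9 | (2S,3S)-2-[(benzyloxy)methyl]-3-{2-[(tert-butyldiphenylsilyl)oxy]ethyl}cyclobutan-1-one | O(Cc1ccccc1)C[C@H]1C(=O)C[C@@H]1CCO[Si](c1ccccc1)(c1ccccc1)C(C)(C)C | intermediate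
10 | (4S,5S)-5-[(benzyloxy)methyl]-4-{2-[(tert-butyldiphenylsilyl)oxy]ethyl}oxolan-2-one | O(Cc1ccccc1)C[C@H]1OC(=O)C[C@@H]1CCO[Si](c1ccccc1)(c1ccccc1)C(C)(C)C | intermediate
11 | lithium enolate of 10 | O(Cc1ccccc1)C[C@H]1OC(O[Li])=C[C@@H]1CCO[Si](c1ccccc1)(c1ccccc1)C(C)(C)C | intermediate
12 | (3S,4S,5S)-5-[(benzyloxy)methyl]-4-{2-[(tert-butyldiphenylsilyl)oxy]ethyl}-3-methyloxolan-2-one | O(Cc1ccccc1)C[C@H]1OC(=O)[C@@H](C)[C@@H]1CCO[Si](c1ccccc1)(c1ccccc1)C(C)(C)C | intermediate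
13 | lithium enolate of 12 | O(Cc1ccccc1)C[C@H]1OC(O[Li])=C(C)[C@@H]1CCO[Si](c1ccccc1)(c1ccccc1)C(C)(C)C | intermediate
14 | (3R,4S,5S)-5-[(benzyloxy)methyl]-4-{2-[(tert-butyldiphenylsilyl)oxy]ethyl}-3-methyloxolan-2-one | O(Cc1ccccc1)C[C@H]1OC(=O)[C@H](C)[C@@H]1CCO[Si](c1ccccc1)(c1ccccc1)C(C)(C)C | intermediate
15 | (3R,4S,5S)-4-{2-[(tert-butyldiphenylsilyl)oxy]ethyl}-5-(hydroxymethyl)-3-methyloxolan-2-one | OC[C@H]1OC(=O)[C@H](C)[C@@H]1CCO[Si](c1ccccc1)(c1ccccc1)C(C)(C)C | intermediate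
16 | (2S,3S,4R)-3-{2-[(tert-butyldiphenylsilyl)oxy]ethyl}-4-methyl-5-oxooxolane-2-carbaldehyde | O=C[C@H]1OC(=O)[C@H](C)[C@@H]1CCO[Si](c1ccccc1)(c1ccccc1)C(C)(C)C | intermediate
17 | (3R,4S,5S)-4-{2-[(tert-butyldiphenylsilyl)oxy]ethyl}-5-[(Z)-2-iodoprop-1-en-1-yl]-3-methyloxolan-2-one | I/C(C)=C\[C@H]1OC(=O)[C@H](C)[C@@H]1CCO[Si](c1ccccc1)(c1ccccc1)C(C)(C)C | intermediate
18 | (Z)-3-[(2S,3S,4R)-3-{2-[(tert-butyldiphenylsilyl)oxy]ethyl}-4-methyl-5-oxooxolan-2-yl]-2-methylprop-2-enal | O=C/C(C)=C\[C@H]1OC(=O)[C@H](C)[C@@H]1CCO[Si](c1ccccc1)(c1ccccc1)C(C)(C)C | intermediate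
19 | (3R,4S,5S)-4-{2-[(tert-butyldiphenylsilyl)oxy]ethyl}-5-[(1Z,3S)-3-hydroxy-2-methylhexa-1,5-dien-1-yl]-3-methyloxolan-2-one | O[C@@H](CC=C)/C(C)=C\[C@H]1OC(=O)[C@H](C)[C@@H]1CCO[Si](c1ccccc1)(c1ccccc1)C(C)(C)C | intermediate
20 | (1Z,3S)-1-[(2S,3S,4R)-3-{2-[(tert-butyldiphenylsilyl)oxy]ethyl}-4-methyl-5-oxooxolan-2-yl]-2-methylhexa-1,5-dien-3-yl acetate | CC(=O)O[C@@H](CC=C)/C(C)=C\[C@H]1OC(=O)[C@H](C)[C@@H]1CCO[Si](c1ccccc1)(c1ccccc1)C(C)(C)C | intermediate
21 | (1Z,3S)-1-[(2S,3S,4R)-3-(2-hydroxyethyl)-4-methyl-5-oxooxolan-2-yl]-2-methylhexa-1,5-dien-3-yl acetate | CC(=O)O[C@@H](CC=C)/C(C)=C\[C@H]1OC(=O)[C@H](C)[C@@H]1CCO | intermediate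
22 | (1Z,3S)-2-methyl-1-[(2S,3S,4R)-4-methyl-5-oxo-3-(2-oxoethyl)oxolan-2-yl]hexa-1,5-dien-3-yl acetate | CC(=O)O[C@@H](CC=C)/C(C)=C\[C@H]1OC(=O)[C@H](C)[C@@H]1CC=O | intermediate
23 | (1Z,3S)-1-[(2S,3S,4R)-3-(2-hydroxy-3-methylbut-3-en-1-yl)-4-methyl-5-oxooxolan-2-yl]-2-methylhexa-1,5-dien-3-yl acetate, both carbinol epimers | CC(=O)O[C@@H](CC=C)/C(C)=C\[C@H]1OC(=O)[C@H](C)[C@@H]1CC(O)C(C)=C | intermediate
24 | (1Z,3S)-2-methyl-1-[(2S,3S,4R)-4-methyl-3-(3-methyl-2-oxobut-3-en-1-yl)-5-oxooxolan-2-yl]hexa-1,5-dien-3-yl acetate | CC(=O)O[C@@H](CC=C)/C(C)=C\[C@H]1OC(=O)[C@H](C)[C@@H]1CC(=O)C(C)=C | intermediate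
25 | (1Z,3S)-1-{(2S,3S,4R)-3-[(2R)-2-hydroxy-3-methylbut-3-en-1-yl]-4-methyl-5-oxooxolan-2-yl}-2-methylhexa-1,5-dien-3-yl acetate | CC(=O)O[C@@H](CC=C)/C(C)=C\[C@H]1OC(=O)[C@H](C)[C@@H]1C[C@@H](O)C(C)=C | intermediate
26 | (1Z,3S)-1-{(2S,3S,4R)-3-[(2R)-2-acetoxy-3-methylbut-3-en-1-yl]-4-methyl-5-oxooxolan-2-yl}-2-methylhexa-1,5-dien-3-yl acetate | CC(=O)O[C@@H](CC=C)/C(C)=C\[C@H]1OC(=O)[C@H](C)[C@@H]1C[C@@H](OC(C)=O)C(C)=C | intermediate
27 | CNP0226482.4, (3S,6S,7S,9R,11R)-3,9-diacetoxy-11,13-dihydrogermacra-1(10)Z,4Z-dien-12,6-olide | CC(=O)O[C@H]1C/C=C(/C)[C@H](OC(C)=O)C[C@@H]2[C@@H](/C=C\1C)OC(=O)[C@@H]2C | target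

**Step count and risks**

Total step count: 19. Longest linear sequence: 18 (steps 1 and 3 to 19; step 2 is a one-step side branch).

Steps most likely to fail:

Step 3. The auxiliary may discriminate the two faces of the keteniminium ion poorly, or the β-alkoxy keteniminium ion may decompose before the unactivated alkene traps it. The fallback takes the lactone core from the chiral pool by conjugate addition instead of cycloaddition. It needs none of compounds 1 to 9, sets out from commercial (S)-5-(hydroxymethyl)furan-2(5H)-one F1 and comes back to the route at compound 10. Acid-catalysed benzylation (benzyl 2,2,2-trichloroacetimidate, TfOH cat.) gives (S)-5-[(benzyloxy)methyl]furan-2(5H)-one F2. Addition of the vinyl cuprate (vinylmagnesium bromide, CuBr·SMe2, Me3SiCl, THF, −78 °C) anti to the C5 substituent gives (4R,5S)-5-[(benzyloxy)methyl]-4-ethenyloxolan-2-one F3. Hydroboration with 9-BBN and oxidation with NaBO3 gives (4S,5S)-5-[(benzyloxy)methyl]-4-(2-hydroxyethyl)oxolan-2-one F4, and silylation with TBDPSCl and imidazole gives 10.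

Step 6. Protonation of enolate 13 may show poor facial discrimination, or the kinetically formed 3,4-cis lactone may equilibrate back to the trans epimer during quench. The fallback sets out from compound 10 and comes back at compound 14. LDA followed by Eschenmoser's salt gives the Mannich base (3R,4S,5S)-5-[(benzyloxy)methyl]-4-{2-[(tert-butyldiphenylsilyl)oxy]ethyl}-3-[(dimethylamino)methyl]oxolan-2-one F5. Quaternisation with MeI and elimination with NaHCO3 give the α-methylene lactone (4S,5S)-5-[(benzyloxy)methyl]-4-{2-[(tert-butyldiphenylsilyl)oxy]ethyl}-3-methylideneoxolan-2-one F6. Homogeneous hydrogenation (H2, RhCl(PPh3)3, benzene/EtOH) should add hydrogen to the exocyclic alkene from the face opposite the C4 side chain, spare the benzyl ether and give 14.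

Step 19. Oligomerisation may compete with ring closure, the hindered 1,1-disubstituted alkene may engage slowly, or the E isomer may form. The fallback closes the ring at the C9–C10 bond by an intramolecular Nozaki–Hiyama–Kishi reaction; it sets out from compound 19 and comes back at compound 27.
- TBSOTf and 2,6-lutidine give the silyl ether (3R,4S,5S)-5-[(1Z,3S)-3-(tert-butyldimethylsilyloxy)-2-methylhexa-1,5-dien-1-yl]-4-{2-[(tert-butyldiphenylsilyl)oxy]ethyl}-3-methyloxolan-2-one F7.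
- Lemieux–Johnson cleavage of the unhindered terminal alkene (OsO4 cat., NaIO4, 2,6-lutidine, dioxane/H2O) gives the aldehyde (3S,4Z)-3-(tert-butyldimethylsilyloxy)-5-[(2S,3S,4R)-3-{2-[(tert-butyldiphenylsilyl)oxy]ethyl}-4-methyl-5-oxooxolan-2-yl]-4-methylpent-4-enal F8.
- Stork–Zhao–Wittig olefination as in step 9 gives the alkenyl iodide (3R,4S,5S)-5-[(1Z,3S,5Z)-3-(tert-butyldimethylsilyloxy)-6-iodo-2-methylhepta-1,5-dien-1-yl]-4-{2-[(tert-butyldiphenylsilyl)oxy]ethyl}-3-methyloxolan-2-one F9.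
- HF·pyridine removes both silyl groups to give the diol (3R,4S,5S)-4-(2-hydroxyethyl)-5-[(1Z,3S,5Z)-3-hydroxy-6-iodo-2-methylhepta-1,5-dien-1-yl]-3-methyloxolan-2-one F10.
- TEMPO and PhI(OAc)2 oxidise only the primary alcohol to the hydroxy aldehyde 2-{(2S,3S,4R)-2-[(1Z,3S,5Z)-3-hydroxy-6-iodo-2-methylhepta-1,5-dien-1-yl]-4-methyl-5-oxooxolan-3-yl}acetaldehyde F11.
- CrCl2 and NiCl2 (cat.) in DMSO at high dilution close the ring to the diol (3S,6S,7S,9R,11R)-3,9-dihydroxy-11,13-dihydrogermacra-1(10)Z,4Z-dien-12,6-olide F12; the C9 configuration rests on macrocyclic control.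
- Ac2O, pyridine and DMAP give 27.

Further compounds

F1 | step 3 | (S)-5-(hydroxymethyl)furan-2(5H)-one | OC[C@H]1OC(=O)C=C1
F2 | step 3 | (S)-5-[(benzyloxy)methyl]furan-2(5H)-one | O(Cc1ccccc1)C[C@H]1OC(=O)C=C1
F3 | step 3 | (4R,5S)-5-[(benzyloxy)methyl]-4-ethenyloxolan-2-one | O(Cc1ccccc1)C[C@H]1OC(=O)C[C@@H]1C=C
F4 | step 3 | (4S,5S)-5-[(benzyloxy)methyl]-4-(2-hydroxyethyl)oxolan-2-one | O(Cc1ccccc1)C[C@H]1OC(=O)C[C@@H]1CCO
F5 | step 6 | (3R,4S,5S)-5-[(benzyloxy)methyl]-4-{2-[(tert-butyldiphenylsilyl)oxy]ethyl}-3-[(dimethylamino)methyl]oxolan-2-one | O(Cc1ccccc1)C[C@H]1OC(=O)[C@@H](CN(C)C)[C@@H]1CCO[Si](c1ccccc1)(c1ccccc1)C(C)(C)C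
F6 | step 6 | (4S,5S)-5-[(benzyloxy)methyl]-4-{2-[(tert-butyldiphenylsilyl)oxy]ethyl}-3-methylideneoxolan-2-one | O(Cc1ccccc1)C[C@H]1OC(=O)C(=C)[C@@H]1CCO[Si](c1ccccc1)(c1ccccc1)C(C)(C)C
F7 | step 19 | (3R,4S,5S)-5-[(1Z,3S)-3-(tert-butyldimethylsilyloxy)-2-methylhexa-1,5-dien-1-yl]-4-{2-[(tert-butyldiphenylsilyl)oxy]ethyl}-3-methyloxolan-2-one | CC(C)(C)[Si](C)(C)O[C@@H](CC=C)/C(C)=C\[C@H]1OC(=O)[C@H](C)[C@@H]1CCO[Si](c1ccccc1)(c1ccccc1)C(C)(C)C
F8 | step 19 | (3S,4Z)-3-(tert-butyldimethylsilyloxy)-5-[(2S,3S,4R)-3-{2-[(tert-butyldiphenylsilyl)oxy]ethyl}-4-methyl-5-oxooxolan-2-yl]-4-methylpent-4-enal | CC(C)(C)[Si](C)(C)O[C@@H](CC=O)/C(C)=C\[C@H]1OC(=O)[C@H](C)[C@@H]1CCO[Si](c1ccccc1)(c1ccccc1)C(C)(C)C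
F9 | step 19 | (3R,4S,5S)-5-[(1Z,3S,5Z)-3-(tert-butyldimethylsilyloxy)-6-iodo-2-methylhepta-1,5-dien-1-yl]-4-{2-[(tert-butyldiphenylsilyl)oxy]ethyl}-3-methyloxolan-2-one | CC(C)(C)[Si](C)(C)O[C@@H](C/C=C(/C)I)/C(C)=C\[C@H]1OC(=O)[C@H](C)[C@@H]1CCO[Si](c1ccccc1)(c1ccccc1)C(C)(C)C
F10 | step 19 | (3R,4S,5S)-4-(2-hydroxyethyl)-5-[(1Z,3S,5Z)-3-hydroxy-6-iodo-2-methylhepta-1,5-dien-1-yl]-3-methyloxolan-2-one | O[C@@H](C/C=C(/C)I)/C(C)=C\[C@H]1OC(=O)[C@H](C)[C@@H]1CCO
F11 | step 19 | 2-{(2S,3S,4R)-2-[(1Z,3S,5Z)-3-hydroxy-6-iodo-2-methylhepta-1,5-dien-1-yl]-4-methyl-5-oxooxolan-3-yl}acetaldehyde | O[C@@H](C/C=C(/C)I)/C(C)=C\[C@H]1OC(=O)[C@H](C)[C@@H]1CC=O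
F12 | step 19 | (3S,6S,7S,9R,11R)-3,9-dihydroxy-11,13-dihydrogermacra-1(10)Z,4Z-dien-12,6-olide | O[C@H]1C/C=C(/C)[C@H](O)C[C@@H]2[C@@H](/C=C\1C)OC(=O)[C@@H]2C
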